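In a one-step world, starting material goes to target and you simply wait; this flask has a second way out, in which target is consumed by starting material.

the same everywhere: starting material 0.20 M; gas 6.9 mM (held); time 8.0 d
- zeta: temperature 65 °C
- gamma: temperature 20 °C
- alpha: temperature 50 °C
- epsilon: temperature 35 °C

    starting material + coupling partner → target, rate k1*[starting material]^2*[coupling partner]^0.5 (k1 = 7.9 × 10⁻⁴ /M^1.5/s, Ea1 = 65.0 kJ/mol)
    gas ⇌ coupling partner, rate k2*(csat - [coupling partner]) (k2 = 0.0027 /s, csat = 6.9 mM)
    starting material + target → side product (k3 = 3.5 × 10⁻⁵ /M/s, Ea3 = 70.0 kJ/mol)
    (constants at 35 °C)

- a species is counted by the starting material in it: one side product counts as two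
- at the start none of coupling partner is dissolved
- all constants are for 35 °C and move with temperature by the activation energies

- the best flask by amount of target, in percent of the starting material charged; "all alike" if 1.5 percentage points covers them all (zeta / gamma / alpha / epsilon / all alike)
- amount of target at the end, in percent of the starting material charged, zeta
- amount of target at the end, in percent of the starting material charged, gamma
- amount of target at the end, in percent of the starting material charged, alpha
- amount of target at the end, in percent of the starting material charged, epsilon

First: let A and P be the concentrations of starting material and target. While the dissolved coupling partner stands at its saturation value, the coupling step runs at S·A/P times the rate of the over-reaction. Here S, the selectivity factor, is the coupling rate constant times the root of the saturation concentration, over the rate constant of the over-reaction. For gamma, S = 2.07. It means how many times faster target is made than consumed when A equals P, and it holds no charge.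

Second: at the start P is zero, so each starting material lost gives target. Late on, each starting material lost by the over-reaction takes a target with it. The two ends join at the peak of target, where P = S·A. Since P cannot pass the charge minus A, the gamma flask stays below 67.4%.

Third: S is 1.87 for epsilon, 1.71 for alpha and 1.58 for zeta. It is higher in gamma than in any of them, so I pick gamma.

Fourth: is one number enough? No, S has no clock. With the coupling partner at saturation, the coupling step by itself brings gamma down to 28.8% of its charge in 8.0 d, and the peak needs A below 32.6%, so I expect gamma to end near its peak. Nor does S hold the gas supply: reckoned at the full charge and the saturation value, zeta's demand for coupling partner is 1.34 times the greatest transfer, so I expect zeta's S to read high early, and zeta is already lowest.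

The forecast says gamma, with 27.5%, 44.5%, 30.5% and 36% for zeta, gamma, alpha and epsilon, since “the 20 °C flask stops close to the yield maximum”.

The flasks give 27.9%, 44.6%, 31.6% and 36.8% in that order, so gamma leads. At 8.00 d, gamma makes target at 0.981 times the rate it uses it. With 0.34 M charged and the same S, a flask otherwise like gamma ends at S·A/P = 0.543, and its target stands at 43.1%.

Its constants are made up; the flask was simulated.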